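# Proposed synthesis of the target by arenophile dearomatisation of a C2 phenyl group

## The problem

The target is a trans-2,3-disubstituted 2,3-dihydrobenzofuran. Ring A (the benzo ring) carries a methoxy group at C7 and a 3-hydroxypropyl chain at C5, C3 of ring B bears a hydroxymethyl group, and C2 is joined through one freely rotating C2–C1' bond to ring C, a cyclohex-1'-ene with a cis-diol at C3' and C4'. Four stereocentres must be set, in two pairs: C2/C3 (trans) and C3'/C4' (cis). Control within each pair is easy, since C3 can be equilibrated to trans once C2 is fixed and the two carbinol centres of a cis-diol arise together, but control between the pairs is hard, because only C2 connects them. The molecule is fragile: the O1–C2 bond is an allylic aryl ether that dissolving metals, hydrogenolysis and strong acid would cleave, the allylic diol ionises or dehydrates in acid, the trisubstituted C1'=C2' alkene must survive every reduction, and the electron-rich ring A is open to electrophiles and oxidants. The enabling feature is ring C itself: C1'–C6' have the carbon count and substitution of a phenyl group on C2 that has taken up two oxygens at its meta and para carbons (C3', C4') and two hydrogens at C5' and C6'. A plain phenyl group can therefore stand in for ring C until late, provided a dearomatisation places a cis-diol at C3'/C4' and distinguishes the two diastereotopic ortho/meta pairs of that phenyl ring.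

## Retrosynthesis

**21 to 19.** Target 21 is traced to its acetonide 20 (only the two ketal C–O bonds are cut) and 20 to the cyclohexa-1',5'-diene 19 by adding back a C5'=C6' double bond. This is preferred to creating C1'=C2' late by elimination, because in 19 both alkenes already sit where a cycloreversion puts them and they differ in substitution (C5'=C6' disubstituted, C1'=C2' trisubstituted). The forward reaction must saturate one alkene of a conjugated diene and leave the other, which is the selectivity diimide offers.

**19 to 15.** Diene 19 is the retro-[4+2] product of the bicyclic diazene 18. Reconnecting C2' and C5' through N=N leads via the cyclic hydrazine 17 to the urazole acetonide 16 and its parent diol 15. The atom count does not fall, but a sensitive diene diol is exchanged for a robust bicycle. Forward, this asks for urazole hydrolysis, oxidation of the hydrazine and spontaneous loss of N2.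

**15 to 12 and 13 (key disconnection).** Cutting the C2'–N and C5'–N bonds and the C3'–O and C4'–O bonds of 15 returns the trans 2-phenyl dihydrobenzofuran diacetate 12 and 4-methyl-1,2,4-triazoline-3,5-dione 13, through cycloadduct 14. Compared with building ring C from acyclic pieces or coupling a preformed enantiopure cyclohexene, this cut removes both ring C stereocentres and all ring C functionality at once and leaves a benzyl-derived phenyl group. The forward step must address the phenyl ring and not ring A, deliver both oxygens anti to the urazole, and choose one of the two diastereotopic ortho/meta pairs under the influence of C2 alone. The last demand is the accepted weakness: the two bicyclic diastereomers are separable at 15, and the unwanted one can be returned to 12.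

**12 to 9.** Diacetate 12 comes from diol 11, 11 from the trans diester 10 by reduction of both esters, and 10 from the cis diester 9 by epimerisation at C3. These are functional-group changes only. Acetates are chosen because they survive the photochemistry and osmylation and leave without an extra step in the basic urazole cleavage. The chain is carried as an ester so that one hydride reduction creates both primary alcohols.

**9 to 8.** The C2–C3 bond is cut to the aryl diazoacetate 8, whose benzyl ether provides C2 with its phenyl group. This is preferred to forming C2–aryl by adding a phenyl nucleophile to a C2 oxocarbenium ion, where loss of the C3 proton would aromatise ring B to a benzofuran. The precursor is achiral. The forward carbene C–H insertion must set C2 absolutely by catalyst control and form the five-membered ring.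

**8 to 4 and 5.** Diazo ester 8 arises from arylacetate 7 by diazo transfer, 7 from arylmalonate 6 by loss of one ester, and 6 from aryl bromide 4 and dimethyl malonate 5 by cutting the aryl–C bond. A cross-coupling is chosen over a multistep homologation of an aldehyde because it installs the two-carbon unit directly on the halide.

**4 to 1.** Benzyl ether 4 is cut at O–CH2 to bromophenol 2 and benzyl bromide 3, and 2 at C–Br to methyl dihydroferulate 1. Bromination is placed before benzylation so that the free phenol directs the halogen to its only open ortho position.

## Roads not taken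

**Alternative 1:** Ireland–Claisen ring contraction. The cut is C2–C3, made by reconnecting C2' to an ester oxygen. Forward, the silyl ketene acetal of the nine-membered arylacetate lactone A2, whose (Z)-aryl enol ether is exocyclic on the cyclohexane, rearranges to the 2,3-cis acid A1, closing ring B and moving the alkene to C1'=C2'.
- Merit: the sigmatropic shift is suprafacial, so the C2' carbinol centre of A2 dictates C2. The relation between ring C and C2, which the chosen plan leaves to a modest substrate bias, is here secured by mechanism. In this respect Alternative 1 is better.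
- Weak points: A2 needs an all-cis 2',3',4'-trioxygenated cyclohexane, a geometrically defined aryl enol ether and closure of a strained nine-membered lactone. The ring-bound boat transition state gives the cis acid A1, so C3 must still be epimerised and the acid reduced.
- Comparison: the chosen plan sets against the better stereocontrol a much shorter route in which ring C costs only a benzyl group, with separation and recycling of diastereomers as the price.

**Alternative 2:** Iminium-catalysed Diels–Alder. The cuts are C3'–C4' and C5'–C6'. Forward, the dienyl acetate A4 on C2 and acrolein A5, activated as its iminium ion by a chiral imidazolidinone salt, combine endo to the cis 3'-acetoxy-4'-formyl cyclohexene A3.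
- Merit: the catalyst fixes C3'/C4' absolutely whatever C2 does, and the acetoxy and alkyl substituents of A4 direct the addition of A5 in the same regiochemical sense. In reagent control of the critical diastereo-relationship this road is better than the chosen one.
- Weak points: the dienyl acetate side chain of A4 has to be assembled on C2 over several steps, and no short entry to it is apparent. A3 is a β-acetoxy aldehyde, prone to epimerisation at C4' and to elimination of acetate. The formyl group must then become hydroxyl by a peracid oxidation in the presence of a trisubstituted alkene and an electron-rich arene.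
- Comparison: the chosen plan is shorter and avoids this labile intermediate, but has to accept substrate control.

**Alternative 3:** Chromanone oxidative ring contraction. The cut is C3–C3a. Forward, the enol ether of the 2-cyclohexenylchroman-4-one A7 is oxidised by a trivalent iodine reagent in an acidic orthoester medium, the ring A carbon migrates from the carbonyl carbon to C3, and the trans methyl ester A6 results.
- Merit: ring C arrives with its diol already configured, so no diastereotopic pair has to be chosen late, and the ester appears at C3 trans to C2. On stereochemical security this is at least equal to the chosen plan.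
- Weak points: A7 requires ring C to be made separately in enantiopure form and a catalyst-controlled ring closure to relate C2 to it. C2 of A7 can epimerise by reversible ring opening. The oxidant meets a trisubstituted alkene, an allylic carbonate and an electron-rich arene.
- Comparison: the chosen plan wins on step economy and on not needing a fragment synthesis, and loses on the certainty of the C2-to-ring-C relationship.

Key step: step 10

## Route

Assumption: the (R)-configured phthaloyl-tert-leucinate dirhodium catalyst is taken to give the 2S series in step 6; if the sense of induction is the opposite, the (S)-configured catalyst is used and nothing else changes.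

Assumption: methyl dihydroferulate 1 is taken as a commercial compound.

Step 1
Reactants: 1 methyl 3-(4-hydroxy-3-methoxyphenyl)propanoate
Product: 2 methyl 3-(3-bromo-4-hydroxy-5-methoxyphenyl)propanoate
Conditions: NBS, i-Pr2NH (10 mol%), CH2Cl2, 0 °C
Reagents that add atoms: N-bromosuccinimide, O=C1CCC(=O)N1Br
Why: Electrophilic aromatic bromination; the free phenol directs the halogen to its only open ortho position (para holds the chain), and the amine-catalysed protocol disfavours attack para to the methoxy group.

Step 2
Reactants: 2 methyl 3-(3-bromo-4-hydroxy-5-methoxyphenyl)propanoate; 3 benzyl bromide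
Product: 4 methyl 3-[4-(benzyloxy)-3-bromo-5-methoxyphenyl]propanoate
Conditions: K2CO3, DMF, rt
Reagents that add atoms: none
Why: Williamson etherification of the phenoxide; the benzyl group is both the phenol protecting group and the future C2 with its phenyl ring.

Step 3
Reactants: 4 methyl 3-[4-(benzyloxy)-3-bromo-5-methoxyphenyl]propanoate; 5 dimethyl malonate
Product: 6 dimethyl 2-[2-(benzyloxy)-3-methoxy-5-(3-methoxy-3-oxopropyl)phenyl]malonate
Conditions: Pd2(dba)3 (1.5 mol%), P(t-Bu)3·HBF4 (6 mol%), K3PO4, toluene, 80 °C
Reagents that add atoms: none
Why: Palladium-catalysed α-arylation of a malonate (Buchwald–Hartwig-type enolate coupling); the bulky electron-rich phosphine drives oxidative addition into the hindered bromide, and the phosphate base leaves the chain ester alone.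

Step 4
Reactants: 6 dimethyl 2-[2-(benzyloxy)-3-methoxy-5-(3-methoxy-3-oxopropyl)phenyl]malonate
Product: 7 methyl 2-[2-(benzyloxy)-3-methoxy-5-(3-methoxy-3-oxopropyl)phenyl]acetate
Conditions: LiCl, H2O, DMSO, 140 °C
Reagents that add atoms: none
Why: Krapcho dealkoxycarbonylation; chloride demethylates one malonate ester and the carboxylate decarboxylates to an aryl-stabilised carbanion, while the unactivated chain ester reacts far more slowly.

Step 5
Reactants: 7 methyl 2-[2-(benzyloxy)-3-methoxy-5-(3-methoxy-3-oxopropyl)phenyl]acetate
Product: 8 methyl 2-[2-(benzyloxy)-3-methoxy-5-(3-methoxy-3-oxopropyl)phenyl]-2-diazoacetate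
Conditions: p-ABSA, DBU, MeCN, 0 °C to rt
Reagents that add atoms: 4-acetamidobenzenesulfonyl azide, CC(=O)Nc1ccc(cc1)S(=O)(=O)N=[N+]=[N-]
Why: Regitz diazo transfer; DBU deprotonates only the arylacetate position, which is far more acidic than the α-position of the chain ester.

Step 6
Reactants: 8 methyl 2-[2-(benzyloxy)-3-methoxy-5-(3-methoxy-3-oxopropyl)phenyl]-2-diazoacetate
Product: 9 methyl (2S,3R)-7-methoxy-5-(3-methoxy-3-oxopropyl)-2-phenyl-2,3-dihydro-1-benzofuran-3-carboxylate (2,3-cis)
Conditions: Rh2(R-PTTL)4 (dirhodium tetrakis[N-phthaloyl-(R)-tert-leucinate], 1 mol%), toluene, −78 °C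
Reagents that add atoms: none
Why: Intramolecular 1,5 C–H insertion of a donor/acceptor rhodium carbene into the benzylic ether C–H bond forms C2–C3 and ring B; the chiral carboxylate ligands select one enantiotopic benzylic hydrogen and so set C2 (S), and the concerted insertion delivers C3 cis under kinetic control, as known for 2-benzyloxyphenyl diazoacetates.

Step 7
Reactants: 9 methyl (2S,3R)-7-methoxy-5-(3-methoxy-3-oxopropyl)-2-phenyl-2,3-dihydro-1-benzofuran-3-carboxylate
Product: 10 methyl (2S,3S)-7-methoxy-5-(3-methoxy-3-oxopropyl)-2-phenyl-2,3-dihydro-1-benzofuran-3-carboxylate (2,3-trans)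
Conditions: NaOMe (0.3 equiv), MeOH, rt
Reagents that add atoms: none
Why: Thermodynamic epimerisation through the C3 ester enolate moves the ester trans to phenyl; C2 should stay intact because expulsion of the phenoxide from the enolate would be a stereoelectronically disfavoured 5-endo ring opening, and the enantiomeric purity is checked here and raised by crystallisation of 10 or 11 if needed.

Step 8
Reactants: 10 methyl (2S,3S)-7-methoxy-5-(3-methoxy-3-oxopropyl)-2-phenyl-2,3-dihydro-1-benzofuran-3-carboxylate
Product: 11 3-[(2S,3R)-3-(hydroxymethyl)-7-methoxy-2-phenyl-2,3-dihydro-1-benzofuran-5-yl]propan-1-ol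
Conditions: LiAlH4, THF, 0 °C
Reagents that add atoms: none
Why: LiAlH4 reduces both methyl esters, creating the C3 hydroxymethyl group and the 3-hydroxypropyl chain in one operation without touching the benzylic ether or either stereocentre.

Step 9
Reactants: 11 3-[(2S,3R)-3-(hydroxymethyl)-7-methoxy-2-phenyl-2,3-dihydro-1-benzofuran-5-yl]propan-1-ol
Product: 12 [(2S,3R)-5-(3-acetoxypropyl)-7-methoxy-2-phenyl-2,3-dihydro-1-benzofuran-3-yl]methyl acetate
Conditions: Ac2O, pyridine, DMAP (cat.), CH2Cl2, rt
Reagents that add atoms: acetic anhydride, CC(=O)OC(C)=O
Why: Standard acylation; the acetates shield both primary alcohols from the triazolinedione and the later ketalisation and leave without an extra step in the basic urazole cleavage.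

Step 10
Reactants: 12 [(2S,3R)-5-(3-acetoxypropyl)-7-methoxy-2-phenyl-2,3-dihydro-1-benzofuran-3-yl]methyl acetate; 13 4-methyl-1,2,4-triazoline-3,5-dione (MTAD)
Product: 15 urazole-bridged bicyclic cis-diol diacetate (urazole nitrogens on C2' and C5' and both hydroxyls at C3' and C4' on the face away from the urazole), via bicyclic diene cycloadduct 14 (not isolated)
Conditions: 13 (2 equiv, in portions), CH2Cl2, white LEDs, −78 °C; then OsO4 (10 mol%), NMO (2 equiv), acetone/H2O, −78 to −50 °C
Reagents that add atoms: osmium tetroxide, O=[Os](=O)(=O)=O; N-methylmorpholine N-oxide, C[N+]1([O-])CCOCC1; water, O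
Why: Visible light excites 13, and the excited triazolinedione adds to the unsubstituted phenyl ring of 12 in a para-[4+2] cycloaddition across C2' and C5', a reaction with no thermal counterpart that is established for monosubstituted benzenes as arenophile dearomatisation. This closes the one new ring, the six-membered 1,2-diaza ring of the 2,3-diazabicyclo[2.2.2]octadiene 14, by cycloaddition with both C–N bonds formed on the same face of the arene. The ortho/meta mode keeps the C2 substituent off a bridgehead and places it on the C1'=C6' alkene, whereas every 1,4-pair of ring A would put a substituent on a bridgehead, so ring A should be left aside on steric grounds. OsO4 then adds to the strained disubstituted C3'=C4' alkene from the face away from the urazole, so the C3' and C4' oxygens are cis and their configuration follows from that of the bridgeheads, while the trisubstituted C1'=C6' alkene reacts far more slowly. The bridgehead centres C2' and C5' are set in the cycloaddition by the choice between the two diastereotopic ortho/meta pairs, and the only bias is the C2 stereocentre, whose ring oxygen and C3 shield the phenyl rotamers unequally. The step therefore needs diastereoselection between two bicyclic adducts; since this bias may be modest, the route relies on chromatographic separation of 15 from its bicyclic diastereomer, with assignment by crystallography of the urazole, and a cinchona-derived ligand on osmium can be screened for a matched case without the route depending on it. Both operations are kept at or below −50 °C because such cycloadducts are known to cyclorevert on warming, which also returns unreacted 14 to 12 for reuse.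

Step 11
Reactants: 15 urazole-bridged bicyclic cis-diol diacetate
Product: 16 acetonide of 15 (3',4'-O-isopropylidene urazole diacetate)
Conditions: 2,2-dimethoxypropane, PPTS (cat.), CH2Cl2, rt
Reagents that add atoms: 2,2-dimethoxypropane, COC(C)(C)OC
Why: Acid-catalysed transketalisation of the cis-diol; the acetonide protects the diol through the basic cleavage and keeps the later cyclohexadiene diol from aromatising.

Step 12
Reactants: 16 acetonide of 15
Product: 19 cyclohexa-1',5'-diene acetonide with both primary alcohols free (C1'=C2' and C5'=C6' alkenes and cis-3',4'-isopropylidenedioxy group on the ring attached to C2), via cyclic hydrazine 17 (not isolated), via cyclic diazene 18 (not isolated)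
Conditions: KOH, i-PrOH, reflux; then 0 °C, AcOH to pH 7; CuCl2 (5 mol%), air, 0 °C to rt
Reagents that add atoms: none
Why: Hydroxide hydrolyses the urazole and both acetates to the cyclic hydrazine, copper-catalysed aerobic oxidation gives the 2,3-diazabicyclo[2.2.2]octa-2,5-diene, and this loses N2 by spontaneous retro-[4+2] cycloreversion to the diene; C3' and C4' are not involved.

Step 13
Reactants: 19 cyclohexa-1',5'-diene acetonide
Product: 20 cyclohex-1'-ene acetonide (3',4'-O-isopropylidene derivative of the target)
Conditions: KO2CN=NCO2K, AcOH, MeOH, 0 °C to rt
Reagents that add atoms: none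
Why: Diimide, formed in the flask from the azodicarboxylate salt, transfers H2 by a concerted syn addition that is very sensitive to substitution, so the disubstituted C5'=C6' alkene is reduced and the trisubstituted C1'=C2' alkene stays, as in diimide reductions of arene cis-dihydrodiol derivatives.

Step 14
Reactants: 20 cyclohex-1'-ene acetonide
Product: 21 (1R,2S)-4-[(2S,3R)-3-(hydroxymethyl)-5-(3-hydroxypropyl)-7-methoxy-2,3-dihydro-1-benzofuran-2-yl]cyclohex-3-ene-1,2-diol
Conditions: 80% aq AcOH, THF, 35 °C
Reagents that add atoms: none
Why: Mild aqueous acid hydrolyses the acetonide; the acid is kept weak so that neither the allylic C3' alcohol nor the allylic O1–C2 ether ionises.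

## Compound list

1 | methyl 3-(4-hydroxy-3-methoxyphenyl)propanoate (methyl dihydroferulate) | COC(=O)CCc1ccc(O)c(OC)c1 | starting material
2 | methyl 3-(3-bromo-4-hydroxy-5-methoxyphenyl)propanoate | COC(=O)CCc1cc(Br)c(O)c(OC)c1 | intermediate
3 | benzyl bromide | BrCc1ccccc1 | starting material
4 | methyl 3-[4-(benzyloxy)-3-bromo-5-methoxyphenyl]propanoate | COC(=O)CCc1cc(Br)c(OCc2ccccc2)c(OC)c1 | intermediate
5 | dimethyl malonate | COC(=O)CC(=O)OC | starting material
6 | dimethyl 2-[2-(benzyloxy)-3-methoxy-5-(3-methoxy-3-oxopropyl)phenyl]malonate | COC(=O)CCc1cc(OC)c(OCc2ccccc2)c(c1)C(C(=O)OC)C(=O)OC | intermediate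
7 | methyl 2-[2-(benzyloxy)-3-methoxy-5-(3-methoxy-3-oxopropyl)phenyl]acetate | COC(=O)CCc1cc(OC)c(OCc2ccccc2)c(CC(=O)OC)c1 | intermediate
8 | methyl 2-[2-(benzyloxy)-3-methoxy-5-(3-methoxy-3-oxopropyl)phenyl]-2-diazoacetate | COC(=O)CCc1cc(OC)c(OCc2ccccc2)c(c1)C(=[N+]=[N-])C(=O)OC | intermediate
9 | methyl (2S,3R)-7-methoxy-5-(3-methoxy-3-oxopropyl)-2-phenyl-2,3-dihydro-1-benzofuran-3-carboxylate (2,3-cis) | COc1cc(CCC(=O)OC)cc2c1O[C@H](c1ccccc1)[C@@H]2C(=O)OC | intermediate
10 | methyl (2S,3S)-7-methoxy-5-(3-methoxy-3-oxopropyl)-2-phenyl-2,3-dihydro-1-benzofuran-3-carboxylate (2,3-trans) | COc1cc(CCC(=O)OC)cc2c1O[C@H](c1ccccc1)[C@H]2C(=O)OC | intermediate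
11 | 3-[(2S,3R)-3-(hydroxymethyl)-7-methoxy-2-phenyl-2,3-dihydro-1-benzofuran-5-yl]propan-1-ol | COc1cc(CCCO)cc2c1O[C@H](c1ccccc1)[C@H]2CO | intermediate
12 | [(2S,3R)-5-(3-acetoxypropyl)-7-methoxy-2-phenyl-2,3-dihydro-1-benzofuran-3-yl]methyl acetate | COc1cc(CCCOC(C)=O)cc2c1O[C@H](c1ccccc1)[C@H]2COC(C)=O | intermediate
13 | 4-methyl-1,2,4-triazoline-3,5-dione (MTAD) | CN1C(=O)N=NC1=O | starting material
14 | cycloadduct of 12 and 13: 2,3-diazabicyclo[2.2.2]octa-5,7-diene with the urazole across C2' and C5', C1'=C6' alkene bearing C2, free C3'=C4' alkene (not isolated) | COc1cc(CCCOC(C)=O)cc2c1O[C@H](C4=C[C@H]5C=C[C@@H]4N4C(=O)N(C)C(=O)N54)[C@H]2COC(C)=O | intermediate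
15 | urazole-bridged bicyclic cis-diol diacetate: C3' and C4' hydroxyls cis, on the face away from the urazole, configured as in the target | COc1cc(CCCOC(C)=O)cc2c1O[C@H](C4=C[C@H]5[C@@H](O)[C@@H](O)[C@@H]4N4C(=O)N(C)C(=O)N54)[C@H]2COC(C)=O | intermediate
16 | acetonide of 15 (3',4'-O-isopropylidene) | COc1cc(CCCOC(C)=O)cc2c1O[C@H](C4=C[C@H]5[C@H]6OC(C)(C)O[C@H]6[C@@H]4N4C(=O)N(C)C(=O)N54)[C@H]2COC(C)=O | intermediate
17 | cyclic hydrazine: 2,3-diazabicyclo[2.2.2]oct-5-ene acetonide with both primary alcohols free (not isolated) | COc1cc(CCCO)cc2c1O[C@H](C4=C[C@H]5[C@H]6OC(C)(C)O[C@H]6[C@@H]4NN5)[C@H]2CO | intermediate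
18 | cyclic diazene: 2,3-diazabicyclo[2.2.2]octa-2,5-diene acetonide (not isolated) | COc1cc(CCCO)cc2c1O[C@H](C4=C[C@H]5[C@H]6OC(C)(C)O[C@H]6[C@@H]4N=N5)[C@H]2CO | intermediate
19 | cyclohexa-1',5'-diene acetonide: 3-[(2S,3R)-2-(cis-3',4'-isopropylidenedioxycyclohexa-1',5'-dien-1'-yl)-3-(hydroxymethyl)-7-methoxy-2,3-dihydro-1-benzofuran-5-yl]propan-1-ol | COc1cc(CCCO)cc2c1O[C@H](C3=C[C@@H]4OC(C)(C)O[C@@H]4C=C3)[C@H]2CO | intermediate
20 | cyclohex-1'-ene acetonide: 3',4'-O-isopropylidene derivative of the target | COc1cc(CCCO)cc2c1O[C@H](C3=C[C@@H]4OC(C)(C)O[C@@H]4CC3)[C@H]2CO | intermediate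
21 | (1R,2S)-4-[(2S,3R)-3-(hydroxymethyl)-5-(3-hydroxypropyl)-7-methoxy-2,3-dihydro-1-benzofuran-2-yl]cyclohex-3-ene-1,2-diol | COc1cc(CCCO)cc2c1O[C@H](C1=C[C@H](O)[C@H](O)CC1)[C@H]2CO | target

## Step count and least certain steps

Total: 14 steps. Longest linear sequence: 14 steps, from 1 to 21; the route is fully linear.

**Step 10 (key step).**
- Most likely problem: poor discrimination between the two diastereotopic ortho/meta pairs of the phenyl ring. C2 is the only stereocentre near the ring and the phenyl group rotates freely, so both bicyclic diastereomers may form in similar amounts.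
- Also likely: incomplete conversion of 12, because excited 13 can decay or be intercepted by the electron-rich ring A or by the activated C2–H bond before it meets the phenyl ring.
- Fallback: a recycling loop that sets out from 12 and comes back to 12. The bicyclic diastereomer of 15, the urazole diol with the opposite bicycle configuration F1, is separated and converted with 1,1'-thiocarbonyldiimidazole into the cyclic thionocarbonate F2. Corey–Winter elimination with 1,3-dimethyl-2-phenyl-1,3,2-diazaphospholidine at 40 °C returns the diastereomeric cycloadduct F3, which cannot persist at that temperature and cycloreverts to 12 and 13. 12 is then resubmitted to step 10.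

**Step 6.**
- Most likely problem: erosion of enantioselectivity. The methoxy group next to the benzyloxy group twists the ether out of the arene plane and may change how the carbene sits in the chiral pocket. Carbene dimerisation may compete at low temperature.
- Fallback: resolution instead of asymmetric catalysis, from 8 back to 10. Insertion with achiral Rh2(OAc)4 gives 9 as a racemate with its enantiomer, the (2R,3S) cis ester F4. Epimerisation as in step 7 gives 10 together with the (2R,3R) trans ester F5, which is removed by preparative chromatography on a chiral stationary phase.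

**Step 12.**
- Most likely problem: decomposition during the long hot hydrolysis of a hindered urazole, or dimerisation by Diels–Alder reaction and aromatisation of diene 19 once it accumulates during neutralisation and oxidation.
- Fallback: a telescoped sequence from 16 to 20 in which the diene never builds up. 16 is heated with excess hydrazine hydrate at 100 °C, which cleaves the urazole and the acetates to 17. The mixture is then stirred in ethanol under air with CuSO4 (cat.). This oxidises 17 to 18, which loses N2 to 19, and the same oxidant turns the excess hydrazine into diimide, which reduces the C5'=C6' alkene as 19 forms. No new compound is made.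

**Step 3.**
- Most likely problem: sluggish coupling at a bromide that is electron-rich and flanked by the benzyloxy group, leading to protodebromination instead of C–C bond formation.
- Fallback: homologation of an aldehyde in place of cross-coupling, from 1 back to 7. Ortho-formylation of 1 (MgCl2, Et3N, paraformaldehyde, MeCN, reflux) gives methyl 3-(3-formyl-4-hydroxy-5-methoxyphenyl)propanoate F6. Benzylation (3, K2CO3) gives the benzyl ether aldehyde F7. Condensation with methyl methylthiomethyl sulfoxide (Triton B, THF) gives the ketene dithioacetal S-oxide F8, and HCl in methanol converts this into 7.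

## Further compounds

F1 | step 10 | bicyclic diastereomer of 15 (urazole-bridged cis-diol diacetate with the opposite configuration at C2', C3', C4' and C5') | COc1cc(CCCOC(C)=O)cc2c1O[C@H](C4=C[C@@H]5[C@H](O)[C@H](O)[C@H]4N4C(=O)N(C)C(=O)N54)[C@H]2COC(C)=O
F2 | step 10 | cyclic thionocarbonate of F1 | COc1cc(CCCOC(C)=O)cc2c1O[C@H](C4=C[C@@H]5[C@@H]6OC(=S)O[C@@H]6[C@H]4N4C(=O)N(C)C(=O)N54)[C@H]2COC(C)=O
F3 | step 10 | bicyclic diastereomer of cycloadduct 14 | COc1cc(CCCOC(C)=O)cc2c1O[C@H](C4=C[C@@H]5C=C[C@H]4N4C(=O)N(C)C(=O)N54)[C@H]2COC(C)=O
F4 | step 6 | methyl (2R,3S)-7-methoxy-5-(3-methoxy-3-oxopropyl)-2-phenyl-2,3-dihydro-1-benzofuran-3-carboxylate (enantiomer of 9, formed with 9 as the racemate) | COc1cc(CCC(=O)OC)cc2c1O[C@@H](c1ccccc1)[C@H]2C(=O)OC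
F5 | step 6 | methyl (2R,3R)-7-methoxy-5-(3-methoxy-3-oxopropyl)-2-phenyl-2,3-dihydro-1-benzofuran-3-carboxylate (enantiomer of 10) | COc1cc(CCC(=O)OC)cc2c1O[C@@H](c1ccccc1)[C@@H]2C(=O)OC
F0 | step 12 | none | none
F6 | step 3 | methyl 3-(3-formyl-4-hydroxy-5-methoxyphenyl)propanoate | COC(=O)CCc1cc(C=O)c(O)c(OC)c1
F7 | step 3 | methyl 3-[4-(benzyloxy)-3-formyl-5-methoxyphenyl]propanoate | COC(=O)CCc1cc(C=O)c(OCc2ccccc2)c(OC)c1
F8 | step 3 | methyl 3-{4-(benzyloxy)-3-methoxy-5-[2-(methylsulfanyl)-2-(methylsulfinyl)ethenyl]phenyl}propanoate (alkene geometry immaterial) | COC(=O)CCc1cc(OC)c(OCc2ccccc2)c(c1)C=C(SC)S(C)=O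
A1 | alternative 1 | 2,3-cis dihydrobenzofuran-3-carboxylic acid from the Ireland–Claisen ring contraction | COc1cc(CCCO[Si](C)(C)C(C)(C)C)cc2c1O[C@H](C1=C[C@H](OC(C)(C)O3)[C@H]3CC1)[C@@H]2C(=O)O
A2 | alternative 1 | nine-membered arylacetate lactone with a (Z)-aryl enol ether exocyclic on the all-cis trioxygenated cyclohexane | COc1cc(CCCO[Si](C)(C)C(C)(C)C)cc2c1O/C=C1/CC[C@H]3OC(C)(C)O[C@H]3[C@H]1OC(=O)C2
A3 | alternative 2 | cis 3'-acetoxy-4'-formyl cyclohexene from the Diels–Alder reaction | COc1cc(CCCO[Si](C)(C)C(C)(C)C)cc2c1O[C@H](C1=C[C@H](OC(C)=O)[C@H](C=O)CC1)[C@H]2CO[Si](C)(C)C(C)(C)C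
A4 | alternative 2 | (E)-dienyl acetate on C2 | COc1cc(CCCO[Si](C)(C)C(C)(C)C)cc2c1O[C@H](C(=C)/C=C/OC(C)=O)[C@H]2CO[Si](C)(C)C(C)(C)C
A5 | alternative 2 | acrolein | C=CC=O
A6 | alternative 3 | trans methyl 2,3-dihydrobenzofuran-3-carboxylate from the ring contraction | COc1cc(CCC(=O)OC)cc2c1O[C@H](C1=C[C@H](OC(=O)O3)[C@H]3CC1)[C@H]2C(=O)OC
A7 | alternative 3 | 2-cyclohexenylchroman-4-one with the carbonate-protected diol | COc1cc(CCC(=O)OC)cc2c1O[C@H](C1=C[C@H](OC(=O)O3)[C@H]3CC1)CC2=O
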